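## Structural features

The target is an 8–5′ neolignan built on a 2,3-dihydrobenzofuran. Ring A (the benzo ring) carries a 7-methoxy group and an (E)-propenoic acid at C5. Ring B (O1, C2, C3, C3a, C7a) carries ring C, a 4-hydroxy-3,5-dimethoxyphenyl group, at C2 and the hydroxymethyl carbon C9 at C3. C2 and C3 are adjacent stereocentres; the SMILES decodes to (2S,3R), with ring C and C9 trans. Trans is the thermodynamically preferred arrangement, so the real difficulty is the absolute configuration of the pair. The fragile point is the benzylic C2–O1 bond para to the free ring-C phenol: acid ionises it and base opens it through a para-quinone methide, and either event can scramble C2. The electron-rich phenol is easily oxidised, and the cinnamic acid alkene and the benzylic ether rule out hydrogenation and hydrogenolysis. The feature exploited is that O1 and C9 sit on the neighbouring carbons C2 and C3, which are the two alkene carbons of an E-stilbene joining ring A (through C3a) to ring C. Adding the ring-A phenol oxygen and a carbonyl carbon across that alkene closes ring B and makes both skeletal bonds and both stereocentres in one step.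

## Logic of the disconnections

12 ⇒ 9 + 10. The Cα=Cβ double bond of the propenoic acid on C5 of ring A is cut, returning two carbons to 10. The acid is the most polar function and is best made last; what remains on ring A is an aldehyde. The forward condensation must give the E acid under conditions mild enough for the free phenol and the C2–O1 bond.

9 ⇒ 8 ⇒ 7. No skeletal bond is cut. The C9 alcohol goes back to a methyl ester, the ring-C phenol to its pivalate and the aldehyde to its dimethyl acetal. In 7 every fragile function is masked and C9 is at the oxidation level a carbonylation delivers. The demand is one of order: the ester must be reduced before the aldehyde is freed and condensed, because the C3 hydrogen next to the ester is acidic and amine base could open ring B by β-elimination of O1. One hydride reagent must take both the ester and the hindered pivalate, and the acidic work-up must cleave the acetal without ionising C2.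

7 ⇒ 6. O1–C2 and C3–C9 are cut, together with the ester C9–OMe bond. This opens ring B, removes both stereocentres and leaves a planar E-stilbene with a free ortho phenol on ring A. It is the largest simplification in the route. The forward step must choose one alkene face (C2), deliver the carbonyl trans to ring C (C3), and capture CO faster than the alkyl palladium loses the C2 hydrogen.

6 ⇒ 5. Only the two acetal C–O bonds are cut. A dimethyl acetal para to a free phenol is the most labile group of the precursor, so it is installed directly before use and not carried through the coupling. The forward step needs a non-acidic isolation.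

5 ⇒ 3 + 4. The bond between the alkene carbon (future C3) and ring A (future C3a) is cut. This gives two benzene derivatives of similar size; 4 already has its halogen ortho to the phenol and para to the formyl group. The forward coupling must be β-selective and E-selective and must tolerate a free phenol, an aldehyde and an aryl pivalate.

3 ⇒ 2 ⇒ 1. The terminal C=CH2 bond is cut back to the aldehyde, then the O–acyl bond back to the phenol. Both steps are routine; the only demand is that the ylide attacks the aldehyde and not the hindered aryl ester.

## Other disconnections considered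

Alternative 1: The cut is through the C2–ring C bond and the C3–C3a bond, made in one three-component step. The ring-C bromide A1 is lithiated and added to the E alkenyl boronic ester A2. The boronate complex is then coupled with the ring-A aryl iodide A3 under Pd(OAc)2 and a chiral MandyPhos ligand. Ring C shifts from boron to C2 while palladium delivers ring A to C3, giving the syn boronic ester A4.

- In its favour: it belongs to an established class of catalytic enantioselective reactions, so on precedent for the asymmetric C–C bond formation it is the better plan. In convergence it is the equal of the chosen plan (three simple pieces against two).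
- Against it: ring B is not closed. Oxidising the C2–B bond of A4 with retention puts the hydroxyl where O1 sits in the target, but ring A already carries its own oxygen. Closure by displacement at C2 would therefore invert and lead to the cis ring. Closure would have to go through ionisation of C2, which is stereoconvergent and makes the ligand-bought C2 control redundant.
- Further costs: an ortho-substituted, electron-rich electrophile and a hindered migrating aryl are demanding for this coupling. Cryogenic organolithium chemistry and four protecting groups are needed. Oxidation, deprotection and cyclisation follow before the same end game.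
- Comparison: the chosen plan closes the ring and sets C2 and C3 in the same step, and is several steps shorter, but rests on an untested step.

Alternative 2: The cut is O1–C7a. The acyclic secondary benzylic alcohol A5, with a triflate at C7a, would be closed by zerovalent palladium from Pd2(dba)3 with a bulky biarylphosphine and Cs2CO3 to give A6.

- In its favour: the C2–O bond is never broken, so C2 is carried through with retention and no quinone methide chemistry is involved. On stereochemical integrity in the ring closure it is the equal of the chosen plan. Intramolecular aryl etherification to five-membered rings is a known reaction class, so on reliability of the key step it is the better plan.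
- Against it: the key step creates no stereocentre. Both centres of A5 must be set beforehand in an acyclic 1,2-diaryl-1,3-diol derivative by a separate asymmetric method.
- The triflate is flanked on both sides, which slows oxidative addition and C–O reductive elimination. The palladium alkoxide of a secondary benzylic alcohol can lose a β-hydrogen, giving a ketone and a reduced arene.
- Comparison: four protecting or activating groups must be installed and removed, so the step count is clearly higher than the seven steps of the chosen plan.

Alternative 3: The cut is O1–C2 by ionisation. Mild acid would convert the diol A7, as either C2 epimer, into the syringyl para-quinone methide. The ring-A phenol adds to C2 to give the trans dihydrobenzofuran A8.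

- In its favour: the closure is biomimetic, stereoconvergent at C2 and needs no metal and no protecting group. On precedent and protecting-group economy it is the better plan. A8 could reach the target by a single Heck reaction with an acrylate, so its end game is at least the equal of the chosen one.
- Against it: C3 must be set earlier, most plausibly with a stoichiometric auxiliary on a ring-A arylacetic acid that itself takes several steps. The trans outcome depends on C3 alone under equilibrating conditions. The free, oxidation-prone syringyl phenol is present throughout. The late Heck reaction would have to engage an electron-rich aryl bromide bearing free hydroxyl groups.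
- Comparison: the chosen plan sets both centres catalytically in the ring-forming step from a stilbene made in three steps, and should be shorter overall. Alternative 3 carries the lower mechanistic risk.

Key step: step 5

The enantiomer of the bisoxazoline that leads to 2S is chosen by trial; whichever it is, nothing else in the route changes.

## Route

Step 1
Reactants: 1 syringaldehyde (4-hydroxy-3,5-dimethoxybenzaldehyde)
Product: 2 4-formyl-2,6-dimethoxyphenyl pivalate
Conditions: PivCl, Et3N, DMAP (cat.), CH2Cl2, 0 °C to rt
Reagents that add atoms: pivaloyl chloride CC(C)(C)C(=O)Cl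
Why: Acylation of a phenol under nucleophilic catalysis; the pivalate resists the ylide and amine bases of steps 2 and 3, keeps the ring-C oxygen from feeding electrons into C2 or being oxidised in step 5, and is removed in the hydride step without a step of its own.

Step 2
Reactants: 2 4-formyl-2,6-dimethoxyphenyl pivalate
Product: 3 4-ethenyl-2,6-dimethoxyphenyl pivalate
Conditions: Ph3PCH3Br, KOtBu, THF, 0 °C; then 2, −78 °C to 0 °C
Reagents that add atoms: methyltriphenylphosphonium bromide C[P+](c1ccccc1)(c1ccccc1)c1ccccc1.[Br-]
Why: Wittig methylenation; the unstabilised ylide should add to the aldehyde far faster than to the pivalate, which is shielded by the tert-butyl group and two ortho methoxy groups, provided the ylide is not used in excess and the temperature is kept low.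

Step 3
Reactants: 3 4-ethenyl-2,6-dimethoxyphenyl pivalate; 4 5-iodovanillin (4-hydroxy-3-iodo-5-methoxybenzaldehyde)
Product: 5 4-[(E)-2-(5-formyl-2-hydroxy-3-methoxyphenyl)ethenyl]-2,6-dimethoxyphenyl pivalate
Conditions: Pd(OAc)2 (5 mol%), P(o-tol)3 (10 mol%), Et3N, DMF, 90 °C
Reagents that add atoms: none
Why: Mizoroki–Heck reaction; oxidative addition into the C–I bond of 4 (activated by the para formyl group), syn insertion of the styrene with aryl transfer to the terminal carbon and syn β-hydride elimination should give the E-stilbene; free ortho phenols, aldehydes and hindered aryl esters are tolerated under amine base.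

Step 4
Reactants: 5 4-[(E)-2-(5-formyl-2-hydroxy-3-methoxyphenyl)ethenyl]-2,6-dimethoxyphenyl pivalate
Product: 6 4-{(E)-2-[5-(dimethoxymethyl)-2-hydroxy-3-methoxyphenyl]ethenyl}-2,6-dimethoxyphenyl pivalate
Conditions: HC(OMe)3, MeOH, PPTS (cat.), rt; Et3N quench, evaporation, short plug of basic Al2O3
Reagents that add atoms: trimethyl orthoformate COC(OC)OC; methanol CO
Why: Acid-catalysed acetalisation driven by the orthoformate as water scavenger; the acetal shields the aldehyde from hydride in step 6 and, being the methanol acetal, only exchanges degenerately in the methanol medium of step 5; it is labile to aqueous acid because it is para to a free phenol, hence the amine quench and non-acidic isolation.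

Step 5
Reactants: 6 4-{(E)-2-[5-(dimethoxymethyl)-2-hydroxy-3-methoxyphenyl]ethenyl}-2,6-dimethoxyphenyl pivalate
Product: 7 methyl (2S,3S)-5-(dimethoxymethyl)-2-[3,5-dimethoxy-4-(pivaloyloxy)phenyl]-7-methoxy-2,3-dihydro-1-benzofuran-3-carboxylate (trans)
Conditions: Pd(OCOCF3)2 (10 mol%), Ph-box [2,2′-isopropylidenebis(4-phenyl-2-oxazoline)] (12 mol%; the enantiomer that gives the (2S,3S) product), p-benzoquinone (1.5 equiv), CO (1 atm), HC(OMe)3 (2 equiv), MeOH, 0 °C
Reagents that add atoms: carbon monoxide [C-]#[O+]; methanol CO
Why: Proposed new method: divalent palladium bound to the bisoxazoline coordinates one face of the E alkene of 6 and the ortho phenol of ring A attacks C2 from the opposite face, a metal-assisted 5-endo-trig closure of ring B (O1–C2) that leaves palladium on C3 as a benzylic alkyl; this alkyl inserts CO with retention and the acyl palladium is cleaved by methanol to the C3 ester (C3–C9), after which benzoquinone returns zerovalent palladium to the divalent state. The closest known reaction types are the intramolecular alkoxypalladation–methoxycarbonylation of hydroxy alkenes, the 5-endo heteropalladation of ortho-vinyl phenols and anilines (which normally ends in the aromatic heterocycle) and bisoxazoline–palladium enantioselective Wacker-type cyclisations; their combination on a 2-hydroxystilbene is without precedent. C2 is controlled by the ligand, which decides the alkene face that palladium occupies and therefore the face the phenol must attack. C3 is controlled by the substrate and the mechanism: anti addition to the E alkene followed by retentive insertion puts the ester trans to ring C, and trans is also the thermodynamic arrangement at the enolisable C3. The step needs carbonylation to outrun loss of the C2 hydrogen, which lies syn to palladium after anti addition; CO saturation, a bidentate ligand that leaves no free cis site, low temperature and η3-benzyl stabilisation of the C3–Pd bond all act in that direction. It also needs alkene activation to outrun formation of an aryloxycarbonyl palladium species that would lead to a six-membered lactone, which the slightly acidic, chloride-free methanol medium favours; benzoquinone is preferred to CuCl2 so that no chloride competes with the chiral ligand and no HCl builds up. In the substrate the pivalate keeps ring C from being oxidised and from ionising the new C2–O1 bond, ring size leaves C2 as the only carbon the oxygen can reach, and the dimethyl acetal merely exchanges with the solvent.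

Step 6
Reactants: 7 methyl (2S,3S)-5-(dimethoxymethyl)-2-[3,5-dimethoxy-4-(pivaloyloxy)phenyl]-7-methoxy-2,3-dihydro-1-benzofuran-3-carboxylate
Product: 9 (2S,3R)-2-(4-hydroxy-3,5-dimethoxyphenyl)-3-(hydroxymethyl)-7-methoxy-2,3-dihydro-1-benzofuran-5-carbaldehyde, via dimethyl acetal diol 8 (not isolated)
Conditions: LiAlH4, THF, −10 °C to 0 °C; then 1 M aq. HCl, THF, rt
Reagents that add atoms: water O
Why: Hydride reduction of esters followed by acetal hydrolysis on acidic work-up; LiAlH4 is used because a borohydride would be expected to leave the doubly ortho-flanked pivalate largely intact, and it should reduce the methyl ester to the C9 alcohol and cleave the pivalate in one operation before the dilute acid quench unmasks the aldehyde. No bond at C2 or C3 is broken; the C3 descriptor changes from S to R only because the CIP ranking changes when CO2Me becomes CH2OH.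

Step 7
Reactants: 9 (2S,3R)-2-(4-hydroxy-3,5-dimethoxyphenyl)-3-(hydroxymethyl)-7-methoxy-2,3-dihydro-1-benzofuran-5-carbaldehyde; 10 malonic acid
Product: 12 (2E)-3-[(2S,3R)-2-(4-hydroxy-3,5-dimethoxyphenyl)-3-(hydroxymethyl)-7-methoxy-2,3-dihydro-1-benzofuran-5-yl]prop-2-enoic acid, via arylidenemalonic acid 11 (not isolated)
Conditions: pyridine, piperidine (cat.), 80 °C; dilute acid work-up
Reagents that add atoms: none
Why: Knoevenagel–Doebner condensation; the iminium formed with piperidine condenses with malonic acid to the arylidenemalonic acid, which decarboxylates in warm pyridine to the thermodynamically preferred E acid. Free phenols and alcohols are tolerated, and the excess malonic acid keeps the ring-C phenol protonated so that the C2–O1 bond is not pushed open.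

## Compound list

1 | syringaldehyde (4-hydroxy-3,5-dimethoxybenzaldehyde) | COc1cc(C=O)cc(OC)c1O | starting material
2 | 4-formyl-2,6-dimethoxyphenyl pivalate | COc1cc(C=O)cc(OC)c1OC(=O)C(C)(C)C | intermediate
3 | 4-ethenyl-2,6-dimethoxyphenyl pivalate | COc1cc(C=C)cc(OC)c1OC(=O)C(C)(C)C | intermediate
4 | 5-iodovanillin (4-hydroxy-3-iodo-5-methoxybenzaldehyde) | COc1cc(C=O)cc(I)c1O | starting material
5 | 4-[(E)-2-(5-formyl-2-hydroxy-3-methoxyphenyl)ethenyl]-2,6-dimethoxyphenyl pivalate | COc1cc(/C=C/c2cc(C=O)cc(OC)c2O)cc(OC)c1OC(=O)C(C)(C)C | intermediate
6 | 4-{(E)-2-[5-(dimethoxymethyl)-2-hydroxy-3-methoxyphenyl]ethenyl}-2,6-dimethoxyphenyl pivalate | COc1cc(/C=C/c2cc(C(OC)OC)cc(OC)c2O)cc(OC)c1OC(=O)C(C)(C)C | intermediate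
7 | methyl (2S,3S)-5-(dimethoxymethyl)-2-[3,5-dimethoxy-4-(pivaloyloxy)phenyl]-7-methoxy-2,3-dihydro-1-benzofuran-3-carboxylate (trans) | COc1cc([C@H]2Oc3c(OC)cc(C(OC)OC)cc3[C@@H]2C(=O)OC)cc(OC)c1OC(=O)C(C)(C)C | intermediate
8 | 4-[(2S,3R)-5-(dimethoxymethyl)-3-(hydroxymethyl)-7-methoxy-2,3-dihydro-1-benzofuran-2-yl]-2,6-dimethoxyphenol | COc1cc([C@H]2Oc3c(OC)cc(C(OC)OC)cc3[C@@H]2CO)cc(OC)c1O | intermediate
9 | (2S,3R)-2-(4-hydroxy-3,5-dimethoxyphenyl)-3-(hydroxymethyl)-7-methoxy-2,3-dihydro-1-benzofuran-5-carbaldehyde | COc1cc([C@H]2Oc3c(OC)cc(C=O)cc3[C@@H]2CO)cc(OC)c1O | intermediate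
10 | malonic acid | O=C(O)CC(=O)O | starting material
11 | 2-{[(2S,3R)-2-(4-hydroxy-3,5-dimethoxyphenyl)-3-(hydroxymethyl)-7-methoxy-2,3-dihydro-1-benzofuran-5-yl]methylidene}propanedioic acid | COc1cc([C@H]2Oc3c(OC)cc(C=C(C(=O)O)C(=O)O)cc3[C@@H]2CO)cc(OC)c1O | intermediate
12 | (2E)-3-[(2S,3R)-2-(4-hydroxy-3,5-dimethoxyphenyl)-3-(hydroxymethyl)-7-methoxy-2,3-dihydro-1-benzofuran-5-yl]prop-2-enoic acid | COc1cc([C@H]2Oc3c(OC)cc(/C=C/C(=O)O)cc3[C@@H]2CO)cc(OC)c1O | target

## Step count and least certain steps

Total step count: 7. Longest linear sequence: 7 steps (1 to 12); 4 and 10 are commercial and enter at steps 3 and 7.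

**Step 5 (key step, proposed new method).** Three things are most likely to go wrong.
- β-Hydride loss from the C3–palladium alkyl could win over CO insertion, because the C2 hydrogen is syn to the metal after anti addition. The ring would then aromatise and both stereocentres would be lost.
- Facial selection of the alkene could be poor, since the ligand must distinguish the two faces of a nearly symmetrical diaryl alkene.
- Carbonylative lactonisation through an aryloxycarbonyl palladium species could divert material.
- Erosion of trans selectivity by a syn oxypalladation pathway is less serious, because brief base equilibration at C3 would repair it.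

Fallback (known chemistry; sets out from 2 and 4, returns at 7): ring B would be closed by enantioselective intramolecular C–H insertion of a dirhodium carbenoid, an established way to cis 2-aryl-2,3-dihydrobenzofuran-3-carboxylates. NaBH4 in MeOH at 0 °C reduces 2 to 4-(hydroxymethyl)-2,6-dimethoxyphenyl pivalate F1. PBr3 in CH2Cl2 converts it into 4-(bromomethyl)-2,6-dimethoxyphenyl pivalate F2. O-Alkylation of 4 with F2 (K2CO3, DMF, rt) gives 4-[(4-formyl-2-iodo-6-methoxyphenoxy)methyl]-2,6-dimethoxyphenyl pivalate F3. Acetalisation as in step 4 gives 4-{[4-(dimethoxymethyl)-2-iodo-6-methoxyphenoxy]methyl}-2,6-dimethoxyphenyl pivalate F4. Palladium-catalysed coupling of the aryl iodide with methyl diazoacetate (Pd(PPh3)4, Ag2CO3, Et3N, toluene, rt) gives methyl 2-diazo-2-[5-(dimethoxymethyl)-2-{[3,5-dimethoxy-4-(pivaloyloxy)phenyl]methoxy}-3-methoxyphenyl]acetate F5. Dirhodium tetrakis[N-phthaloyl-(R)-tert-leucinate], Rh2(R-PTTL)4 (or its mirror image, whichever leads to 2S), in toluene at −60 °C inserts the carbenoid into the benzylic C–H bond next to oxygen. This gives methyl (2S,3R)-5-(dimethoxymethyl)-2-[3,5-dimethoxy-4-(pivaloyloxy)phenyl]-7-methoxy-2,3-dihydro-1-benzofuran-3-carboxylate (cis) F6. A catalytic amount of NaOMe in MeOH at 0 °C, which the hindered pivalate should tolerate, epimerises C3 to the trans ester 7.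

**Step 7.** Base-triggered opening of ring B through the para-quinone methide of the free ring-C phenol is the main concern. The para formyl group makes the ring-A oxygen a better leaving group until the aldehyde has condensed. The result would be epimerisation at C2 or capture of the quinone methide by piperidine. Incomplete decarboxylation is a lesser concern.

Fallback (sets out from 9, returns at 12): a neutral Wittig reaction with methyl (triphenylphosphoranylidene)acetate in toluene at 60 °C gives methyl (2E)-3-[(2S,3R)-2-(4-hydroxy-3,5-dimethoxyphenyl)-3-(hydroxymethyl)-7-methoxy-2,3-dihydro-1-benzofuran-5-yl]prop-2-enoate F7. LiOH in aqueous THF at rt hydrolyses it to 12.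

**Step 6.** Once the pivalate has fallen off in the presence of excess hydride, the ring-C phenoxide could expel O1 and the resulting quinone methide would be reduced, which is a reductive ring opening. Over-long contact with aqueous acid could also ionise C2 and epimerise it.

Fallback (sets out from 7, returns at 8): the three events are separated so that hydride and free phenoxide never meet. LiBH4 in THF at 0 °C reduces only the methyl ester and gives 4-[(2S,3R)-5-(dimethoxymethyl)-3-(hydroxymethyl)-7-methoxy-2,3-dihydro-1-benzofuran-2-yl]-2,6-dimethoxyphenyl pivalate F8. NaOMe in MeOH at rt removes the pivalate by methanolysis to give 8. PPTS in wet acetone then frees the aldehyde to give 9, and the route continues with step 7.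

**Step 2.** Acyl transfer from the aryl pivalate to the ylide could compete, since an aryl ester is an activated acyl donor. The electron-rich styrene could also polymerise on concentration.

Fallback (sets out from 1 and 10, returns at 3): a decarboxylative Knoevenagel–Doebner reaction of 1 with 10 (piperidine, DMF, 130 °C) gives 4-ethenyl-2,6-dimethoxyphenol F9. Pivaloylation (PivCl, Et3N, DMAP, CH2Cl2, 0 °C) then gives 3.

## Further compounds

F1 | step 5 | 4-(hydroxymethyl)-2,6-dimethoxyphenyl pivalate | COc1cc(CO)cc(OC)c1OC(=O)C(C)(C)C
F2 | step 5 | 4-(bromomethyl)-2,6-dimethoxyphenyl pivalate | COc1cc(CBr)cc(OC)c1OC(=O)C(C)(C)C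
F3 | step 5 | 4-[(4-formyl-2-iodo-6-methoxyphenoxy)methyl]-2,6-dimethoxyphenyl pivalate | COc1cc(COc2c(I)cc(C=O)cc2OC)cc(OC)c1OC(=O)C(C)(C)C
F4 | step 5 | 4-{[4-(dimethoxymethyl)-2-iodo-6-methoxyphenoxy]methyl}-2,6-dimethoxyphenyl pivalate | COc1cc(COc2c(I)cc(C(OC)OC)cc2OC)cc(OC)c1OC(=O)C(C)(C)C
F5 | step 5 | methyl 2-diazo-2-[5-(dimethoxymethyl)-2-{[3,5-dimethoxy-4-(pivaloyloxy)phenyl]methoxy}-3-methoxyphenyl]acetate | COC(=O)C(=[N+]=[N-])c1cc(C(OC)OC)cc(OC)c1OCc1cc(OC)c(OC(=O)C(C)(C)C)c(OC)c1
F6 | step 5 | methyl (2S,3R)-5-(dimethoxymethyl)-2-[3,5-dimethoxy-4-(pivaloyloxy)phenyl]-7-methoxy-2,3-dihydro-1-benzofuran-3-carboxylate (cis) | COc1cc([C@H]2Oc3c(OC)cc(C(OC)OC)cc3[C@H]2C(=O)OC)cc(OC)c1OC(=O)C(C)(C)C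
F7 | step 7 | methyl (2E)-3-[(2S,3R)-2-(4-hydroxy-3,5-dimethoxyphenyl)-3-(hydroxymethyl)-7-methoxy-2,3-dihydro-1-benzofuran-5-yl]prop-2-enoate | COc1cc([C@H]2Oc3c(OC)cc(/C=C/C(=O)OC)cc3[C@@H]2CO)cc(OC)c1O
F8 | step 6 | 4-[(2S,3R)-5-(dimethoxymethyl)-3-(hydroxymethyl)-7-methoxy-2,3-dihydro-1-benzofuran-2-yl]-2,6-dimethoxyphenyl pivalate | COc1cc([C@H]2Oc3c(OC)cc(C(OC)OC)cc3[C@@H]2CO)cc(OC)c1OC(=O)C(C)(C)C
F9 | step 2 | 4-ethenyl-2,6-dimethoxyphenol | COc1cc(C=C)cc(OC)c1O
A1 | alternative 1 | 5-bromo-1,3-dimethoxy-2-(methoxymethoxy)benzene | COCOc1c(OC)cc(Br)cc1OC
A2 | alternative 1 | tert-butyldimethyl{[(2E)-3-(4,4,5,5-tetramethyl-1,3,2-dioxaborolan-2-yl)prop-2-en-1-yl]oxy}silane | CC(C)(C)[Si](C)(C)OC/C=C/B1OC(C)(C)C(C)(C)O1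
A3 | alternative 1 | 2-[3-iodo-5-methoxy-4-(methoxymethoxy)phenyl]-1,3-dioxolane | COCOc1c(I)cc(C2OCCO2)cc1OC
A4 | alternative 1 | syn 1,2-diaryl-3-(tert-butyldimethylsilyloxy)propyl pinacol boronic ester, C3 as in the target | COc1cc([C@@H](B2OC(C)(C)C(C)(C)O2)[C@@H](CO[Si](C)(C)C(C)(C)C)c2cc(C3OCCO3)cc(OC)c2OCOC)cc(OC)c1OCOC
A5 | alternative 2 | 2-[3-(tert-butyldimethylsilyloxy)-1-hydroxy-1-(3,5-dimethoxy-4-(methoxymethoxy)phenyl)propan-2-yl]-4-(1,3-dioxolan-2-yl)-6-methoxyphenyl triflate, C2 and C3 as in the target | COc1cc([C@@H](O)[C@@H](CO[Si](C)(C)C(C)(C)C)c2cc(C3OCCO3)cc(OC)c2OS(=O)(=O)C(F)(F)F)cc(OC)c1OCOC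
A6 | alternative 2 | protected trans 2-aryl-3-(silyloxymethyl)-7-methoxy-2,3-dihydrobenzofuran-5-carbaldehyde dioxolane acetal | COc1cc([C@H]2Oc3c(OC)cc(C4OCCO4)cc3[C@@H]2CO[Si](C)(C)C(C)(C)C)cc(OC)c1OCOC
A7 | alternative 3 | 2-(5-bromo-2-hydroxy-3-methoxyphenyl)-1-(4-hydroxy-3,5-dimethoxyphenyl)propane-1,3-diol, C3 as in the target, either C2 epimer | COc1cc(C(O)[C@@H](CO)c2cc(Br)cc(OC)c2O)cc(OC)c1O
A8 | alternative 3 | trans 5-bromo-3-(hydroxymethyl)-7-methoxy-2-(4-hydroxy-3,5-dimethoxyphenyl)-2,3-dihydrobenzofuran | COc1cc([C@H]2Oc3c(OC)cc(Br)cc3[C@@H]2CO)cc(OC)c1O
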